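**Retrosynthetic overview**

1. The strategy rests on the pyranone ring of unit 1 (the 2,3-diarylchromone): its ring oxygen O1 sits on C8a, which is ortho to the C4 carbonyl. The ring is therefore cut at C3–C4 (aroylation of an enolate) and at O1–C8a (displacement of a fluoride on C8a that the C4 ketone activates).
2. Acid 1, as tert-butyl ester 2, and acetophenone 3 give benzyl aryl ketone 4 by α-arylation. Fluoroarene 5 gives acid chloride 9 through iminium salt 6, aldehyde 7 and acid 8. Ketone 4 and acid chloride 9 are joined through diketone 10 to chromone 11; this closes the pyranone of unit 1, the first ring formed.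
3. The pyranone of unit 2 (the flavone) is cut at C2–C3 and O1–C2 (Baker–Venkataraman logic). Acid 12 and phenol 14, made from acetophenone 13, give ester 15, diketone 16 and flavone 17; this is the second ring formed.
4. BCl3 then removes the three benzyl ethers and the chelated 5-methyl ether of unit 1 to give target 18.

Key step: step 6

Remark: the target has no stereocentre, so no stereocontrol is needed. Unit 1 is the 2,3-diarylchromone and unit 2 is the flavone throughout.

**Route**

Step 1
Reactants: 1 3-bromo-4-methoxybenzoic acid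
Product: 2 tert-butyl 3-bromo-4-methoxybenzoate
Conditions: Cl3CC(=NH)OtBu (2 equiv), BF3·OEt2 (cat.), CH2Cl2/cyclohexane, rt
Reagents that add atoms: tert-butyl 2,2,2-trichloroacetimidate, CC(C)(C)OC(=N)C(Cl)(Cl)Cl
Why: Acid-promoted tert-butyl transfer from the trichloroacetimidate to the carboxylic acid gives the tert-butyl ester, which tolerates NaOtBu and LiN(SiMe3)2 and is later removed by acid without loss of benzyl ethers.

Step 2
Reactants: 2 tert-butyl 3-bromo-4-methoxybenzoate; 3 4'-(benzyloxy)acetophenone
Product: 4 tert-butyl 3-[2-(4-benzyloxyphenyl)-2-oxoethyl]-4-methoxybenzoate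
Conditions: Pd(OAc)2 (2 mol %), XPhos (4 mol %), NaOtBu (2.2 equiv), toluene, 70 °C
Reagents that add atoms: none
Why: Palladium-catalysed ketone α-arylation (oxidative addition of 2 to zerovalent palladium, exchange with the sodium enolate of 3, reductive elimination) should stop after one arylation, because the ortho-methoxy group hinders a second one and the more acidic product is held as its enolate; the tert-butyl ester is inert to tert-butoxide.

Step 3
Reactants: 5 1-fluoro-3,5-dimethoxybenzene
Product: 7 2-fluoro-4,6-dimethoxybenzaldehyde, via iminium salt 6 (not isolated)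
Conditions: POCl3, DMF, 0 → 60 °C; then aq NaOAc, rt
Reagents that add atoms: N,N-dimethylformamide, CN(C)C=O; water, O
Why: Vilsmeier–Haack formylation should go mainly at C2, which is para to one methoxy group, ortho to the other and less hindered than C4 between the two methoxy groups; the minor isomer formylated at C4 is removed by crystallisation or chromatography.

Step 4
Reactants: 7 2-fluoro-4,6-dimethoxybenzaldehyde
Product: 8 2-fluoro-4,6-dimethoxybenzoic acid
Conditions: NaClO2, NaH2PO4, 2-methyl-2-butene, t-BuOH/H2O, rt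
Reagents that add atoms: sodium chlorite, [Na+].[O-]Cl=O
Why: Pinnick oxidation converts the aldehyde to the acid, and 2-methyl-2-butene traps the hypochlorous acid so the electron-rich ring is not chlorinated.

Step 5
Reactants: 8 2-fluoro-4,6-dimethoxybenzoic acid
Product: 9 2-fluoro-4,6-dimethoxybenzoyl chloride
Conditions: (COCl)2, DMF (cat.), CH2Cl2, 0 °C → rt; concentrate, use crude
Reagents that add atoms: oxalyl chloride, O=C(Cl)C(=O)Cl
Why: DMF-catalysed chlorination with oxalyl chloride gives the acid chloride with only volatile by-products, so it can be used without purification.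

Step 6
Reactants: 4 tert-butyl 3-[2-(4-benzyloxyphenyl)-2-oxoethyl]-4-methoxybenzoate; 9 2-fluoro-4,6-dimethoxybenzoyl chloride
Product: 11 tert-butyl 3-[2-(4-benzyloxyphenyl)-5,7-dimethoxy-4-oxochromen-3-yl]-4-methoxybenzoate, via 2-aryl-1,3-diketone 10 (not isolated)
Conditions: LiN(SiMe3)2 (2.1 equiv), THF, −78 °C; MgBr2·OEt2 (1.2 equiv), −78 → −20 °C; 9 (1.05 equiv), −78 °C → rt; aq NH4Cl, extract, concentrate; then K2CO3 (3 equiv), DMF, 90 °C
Reagents that add atoms: none
Why: LiN(SiMe3)2 removes a proton from the doubly activated CH2 of 4, and the magnesium enolate formed with MgBr2·OEt2 attacks the acid chloride carbon of 9 through carbon (Claisen-type C-aroylation, bond C3–C4), the second equivalent of base holding the product as its chelated diketonate 10. After the solvent change, K2CO3 regenerates the enolate of 10, whose oxygen on the 4-benzyloxyphenyl side adds to the fluorine-bearing carbon to give a Meisenheimer intermediate stabilised by the ortho ketone, and loss of fluoride forms bond O1–C8a. The closest known reaction type is the preparation of chromones and 4-quinolones from ketone enolates or enamines and 2-halobenzoyl chlorides by acylation followed by intramolecular SNAr. The pyranone of unit 1 closes as a six-membered ring by addition–elimination at an sp2 carbon, formally a 6-endo-trig attack on the C4a=C8a bond of the aryl ketone; no stereocentre is formed and the methine centre of 10 disappears on enolisation. The step needs acylation on carbon and not on oxygen, which the chelating magnesium counter-ion and the stability of the diketonate favour (an enol ester formed first can hand its acyl group to remaining enolate), and it needs closure by the correct oxygen, which is fixed because only the oxygen of the benzyloxyphenyl ketone can reach the C–F carbon in a six-membered ring. Both methoxy groups are meta to fluorine and so do not deactivate the carbon under attack, and the tert-butyl ester and the benzyl ether are inert to both bases.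

Step 7
Reactants: 11 tert-butyl 3-[2-(4-benzyloxyphenyl)-5,7-dimethoxy-4-oxochromen-3-yl]-4-methoxybenzoate
Product: 12 3-[2-(4-benzyloxyphenyl)-5,7-dimethoxy-4-oxochromen-3-yl]-4-methoxybenzoic acid
Conditions: CF3CO2H/CH2Cl2 (1:4), rt
Reagents that add atoms: none
Why: Acidolysis of the tert-butyl ester (loss of the tert-butyl cation as 2-methylpropene) frees the benzoic acid, while aryl benzyl and aryl methyl ethers are stable to CF3CO2H at room temperature.

Step 8
Reactants: 13 2,4,6-trihydroxyacetophenone
Product: 14 1-[2,4-bis(benzyloxy)-6-hydroxyphenyl]ethanone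
Conditions: BnBr (2.1 equiv), K2CO3 (2.2 equiv), DMF, rt
Reagents that add atoms: benzyl bromide, BrCc1ccccc1
Why: Williamson etherification with two equivalents of benzyl bromide alkylates the para hydroxyl and one ortho hydroxyl, while the remaining ortho hydroxyl is hydrogen-bonded to the acetyl carbonyl and stays free.

Step 9
Reactants: 12 3-[2-(4-benzyloxyphenyl)-5,7-dimethoxy-4-oxochromen-3-yl]-4-methoxybenzoic acid; 14 1-[2,4-bis(benzyloxy)-6-hydroxyphenyl]ethanone
Product: 15 2-acetyl-3,5-bis(benzyloxy)phenyl 3-[2-(4-benzyloxyphenyl)-5,7-dimethoxy-4-oxochromen-3-yl]-4-methoxybenzoate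
Conditions: EDC·HCl (1.5 equiv), DMAP (0.5 equiv), CH2Cl2, rt
Reagents that add atoms: none
Why: Steglich esterification, in which the carbodiimide activates the acid and DMAP passes it on as an acylpyridinium ion reactive enough to acylate the hydrogen-bonded phenol.

Step 10
Reactants: 15 2-acetyl-3,5-bis(benzyloxy)phenyl 3-[2-(4-benzyloxyphenyl)-5,7-dimethoxy-4-oxochromen-3-yl]-4-methoxybenzoate
Product: 16 1-[2,4-bis(benzyloxy)-6-hydroxyphenyl]-3-{3-[2-(4-benzyloxyphenyl)-5,7-dimethoxy-4-oxochromen-3-yl]-4-methoxyphenyl}propane-1,3-dione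
Conditions: LiN(SiMe3)2 (3 equiv), THF, −78 → 0 °C; aq HCl
Reagents that add atoms: none
Why: Baker–Venkataraman rearrangement, in which the lithium enolate of the acetyl group attacks the neighbouring aryl ester carbonyl and the aroyl group moves from oxygen to carbon (bond C2–C3 of unit 2); the non-nucleophilic amide base does not add to C2 of the chromone of unit 1.

Step 11
Reactants: 16 1-[2,4-bis(benzyloxy)-6-hydroxyphenyl]-3-{3-[2-(4-benzyloxyphenyl)-5,7-dimethoxy-4-oxochromen-3-yl]-4-methoxyphenyl}propane-1,3-dione
Product: 17 5,7-bis(benzyloxy)-2-{3-[2-(4-benzyloxyphenyl)-5,7-dimethoxy-4-oxochromen-3-yl]-4-methoxyphenyl}chromen-4-one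
Conditions: TsOH·H2O (0.2 equiv), toluene, 90 °C
Reagents that add atoms: none
Why: Acid-catalysed cyclodehydration, in which the free phenol adds to the distal carbonyl of the 1,3-diketone and water is lost to give the pyranone of unit 2 (bond O1–C2), under acid mild enough to keep the benzyl ethers.

Step 12
Reactants: 17 5,7-bis(benzyloxy)-2-{3-[2-(4-benzyloxyphenyl)-5,7-dimethoxy-4-oxochromen-3-yl]-4-methoxyphenyl}chromen-4-one
Product: 18 5,7-dihydroxy-2-{3-[5-hydroxy-2-(4-hydroxyphenyl)-7-methoxy-4-oxochromen-3-yl]-4-methoxyphenyl}chromen-4-one (target)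
Conditions: BCl3 (1 M in CH2Cl2, 8 equiv), pentamethylbenzene (9 equiv), CH2Cl2, −78 → 0 °C, then rt; MeOH quench
Reagents that add atoms: none
Why: Lewis-acid ether cleavage, in which BCl3 removes the three aryl benzyl ethers (the benzyl cation is trapped by pentamethylbenzene) and, through chelation between the C4 carbonyl and O5, the peri 5-methyl ether of unit 1, whereas the unchelated 7-methyl ether of unit 1 and the methyl ether on the bridging ring should resist BCl3 at or below room temperature.

**Compound list**

1 | 3-bromo-4-methoxybenzoic acid | COc1ccc(C(=O)O)cc1Br | starting material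
2 | tert-butyl 3-bromo-4-methoxybenzoate | COc1ccc(C(=O)OC(C)(C)C)cc1Br | intermediate
3 | 4'-(benzyloxy)acetophenone | CC(=O)c1ccc(OCc2ccccc2)cc1 | starting material
4 | tert-butyl 3-[2-(4-benzyloxyphenyl)-2-oxoethyl]-4-methoxybenzoate | COc1ccc(C(=O)OC(C)(C)C)cc1CC(=O)c1ccc(OCc2ccccc2)cc1 | intermediate
5 | 1-fluoro-3,5-dimethoxybenzene | COc1cc(F)cc(OC)c1 | starting material
6 | N-[(2-fluoro-4,6-dimethoxyphenyl)methylidene]-N-methylmethanaminium chloride (iminium salt, not isolated) | COc1cc(F)c(C=[N+](C)C)c(OC)c1.[Cl-] | intermediate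
7 | 2-fluoro-4,6-dimethoxybenzaldehyde | COc1cc(F)c(C=O)c(OC)c1 | intermediate
8 | 2-fluoro-4,6-dimethoxybenzoic acid | COc1cc(F)c(C(=O)O)c(OC)c1 | intermediate
9 | 2-fluoro-4,6-dimethoxybenzoyl chloride | COc1cc(F)c(C(Cl)=O)c(OC)c1 | intermediate
10 | tert-butyl 3-[1-(4-benzyloxyphenyl)-3-(2-fluoro-4,6-dimethoxyphenyl)-1,3-dioxopropan-2-yl]-4-methoxybenzoate (racemic enolisable methine, not isolated) | COc1ccc(C(=O)OC(C)(C)C)cc1C(C(=O)c1ccc(OCc2ccccc2)cc1)C(=O)c1c(F)cc(OC)cc1OC | intermediate
11 | tert-butyl 3-[2-(4-benzyloxyphenyl)-5,7-dimethoxy-4-oxochromen-3-yl]-4-methoxybenzoate | COc1cc(OC)c2c(=O)c(-c3cc(C(=O)OC(C)(C)C)ccc3OC)c(-c3ccc(OCc4ccccc4)cc3)oc2c1 | intermediate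
12 | 3-[2-(4-benzyloxyphenyl)-5,7-dimethoxy-4-oxochromen-3-yl]-4-methoxybenzoic acid | COc1cc(OC)c2c(=O)c(-c3cc(C(=O)O)ccc3OC)c(-c3ccc(OCc4ccccc4)cc3)oc2c1 | intermediate
13 | 2,4,6-trihydroxyacetophenone | CC(=O)c1c(O)cc(O)cc1O | starting material
14 | 1-[2,4-bis(benzyloxy)-6-hydroxyphenyl]ethanone | CC(=O)c1c(O)cc(OCc2ccccc2)cc1OCc1ccccc1 | intermediate
15 | 2-acetyl-3,5-bis(benzyloxy)phenyl 3-[2-(4-benzyloxyphenyl)-5,7-dimethoxy-4-oxochromen-3-yl]-4-methoxybenzoate | COc1cc(OC)c2c(=O)c(-c3cc(C(=O)Oc4cc(OCc5ccccc5)cc(OCc5ccccc5)c4C(C)=O)ccc3OC)c(-c3ccc(OCc4ccccc4)cc3)oc2c1 | intermediate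
16 | 1-[2,4-bis(benzyloxy)-6-hydroxyphenyl]-3-{3-[2-(4-benzyloxyphenyl)-5,7-dimethoxy-4-oxochromen-3-yl]-4-methoxyphenyl}propane-1,3-dione | COc1cc(OC)c2c(=O)c(-c3cc(C(=O)CC(=O)c4c(O)cc(OCc5ccccc5)cc4OCc4ccccc4)ccc3OC)c(-c3ccc(OCc4ccccc4)cc3)oc2c1 | intermediate
17 | 5,7-bis(benzyloxy)-2-{3-[2-(4-benzyloxyphenyl)-5,7-dimethoxy-4-oxochromen-3-yl]-4-methoxyphenyl}chromen-4-one | COc1cc(OC)c2c(=O)c(-c3cc(-c4cc(=O)c5c(OCc6ccccc6)cc(OCc6ccccc6)cc5o4)ccc3OC)c(-c3ccc(OCc4ccccc4)cc3)oc2c1 | intermediate
18 | 5,7-dihydroxy-2-{3-[5-hydroxy-2-(4-hydroxyphenyl)-7-methoxy-4-oxochromen-3-yl]-4-methoxyphenyl}chromen-4-one | COc1cc(O)c2c(=O)c(-c3cc(-c4cc(=O)c5c(O)cc(O)cc5o4)ccc3OC)c(-c3ccc(O)cc3)oc2c1 | target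

**Step count**

Total: 12 steps. Longest linear sequence: 9 steps (from 5 through steps 3, 4, 5, 6, 7, 9, 10, 11 and 12).

**Steps most likely to fail**

Step 6. The hindered enolate of 4 may be acylated on oxygen by the doubly ortho-substituted acid chloride, giving an enol ester that cannot close, so too little diketone reaches the displacement. The fallback sets out from ketone 4 and aldehyde 7 and replaces the acylation by an aldol addition, which can only form the bond at carbon. The lithium enolate of 4 (LiN(SiMe3)2, THF, −78 °C) should add to 7 to give the β-hydroxy ketone tert-butyl 3-[1-(4-benzyloxyphenyl)-3-(2-fluoro-4,6-dimethoxyphenyl)-3-hydroxy-1-oxopropan-2-yl]-4-methoxybenzoate F1 as a mixture of diastereomers, both centres being removed later. Oxidation of F1 with Dess–Martin periodinane (CH2Cl2, rt) should give diketone 10, now isolated. The fallback comes back to the route at 10, which is closed with K2CO3 in DMF as in step 6 to give 11.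

Step 12. The single treatment with BCl3 may cleave the unchelated methyl ethers on prolonged exposure, stop before the 5-methyl ether of unit 1 is gone, or benzylate the phloroglucinol ring of unit 2 on carbon. The fallback sets out from 17 and separates the two tasks. Hydrogenolysis (H2, palladium on carbon (Pd/C), THF/MeOH, rt) should give 5,7-dihydroxy-2-{3-[2-(4-hydroxyphenyl)-5,7-dimethoxy-4-oxochromen-3-yl]-4-methoxyphenyl}chromen-4-one F2. Chelation-controlled demethylation of F2 with AlCl3 in MeCN (0 °C → rt, then aq HCl) should then remove only the methyl ether peri to the C4 carbonyl of unit 1. The fallback comes back to the route at 18.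

Step 9. Esterification of the hydrogen-bonded phenol of 14, which lies ortho to the acetyl group, may be slow, so the activated acid rearranges to an N-acylurea. The fallback sets out from acid 12 and forms the diketone directly by C-aroylation of an acetophenone dianion. Oxalyl chloride with catalytic DMF (CH2Cl2, 0 °C → rt) should convert 12 into 3-[2-(4-benzyloxyphenyl)-5,7-dimethoxy-4-oxochromen-3-yl]-4-methoxybenzoyl chloride F3. The lithium dianion of 14 (LiN(SiMe3)2, 3.5 equiv, THF, −78 °C) is then acylated by F3 on the enolate carbon; any ester formed on the phenoxide oxygen would rearrange under the same base. The fallback comes back to the route at diketone 16 and bypasses 15.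

**Further compounds**

F1 | step 6 | tert-butyl 3-[1-(4-benzyloxyphenyl)-3-(2-fluoro-4,6-dimethoxyphenyl)-3-hydroxy-1-oxopropan-2-yl]-4-methoxybenzoate (mixture of diastereomers) | COc1ccc(C(=O)OC(C)(C)C)cc1C(C(=O)c1ccc(OCc2ccccc2)cc1)C(O)c1c(F)cc(OC)cc1OC
F2 | step 12 | 5,7-dihydroxy-2-{3-[2-(4-hydroxyphenyl)-5,7-dimethoxy-4-oxochromen-3-yl]-4-methoxyphenyl}chromen-4-one | COc1cc(OC)c2c(=O)c(-c3cc(-c4cc(=O)c5c(O)cc(O)cc5o4)ccc3OC)c(-c3ccc(O)cc3)oc2c1
F3 | step 9 | 3-[2-(4-benzyloxyphenyl)-5,7-dimethoxy-4-oxochromen-3-yl]-4-methoxybenzoyl chloride | COc1cc(OC)c2c(=O)c(-c3cc(C(Cl)=O)ccc3OC)c(-c3ccc(OCc4ccccc4)cc3)oc2c1
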